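# Pongaflavanol: synthesis proposal

## The problem

Pongaflavanol 13 is a flavan-4-ol whose ring A is no longer aromatic. Ring A is a cyclohexa-2,4-dienone, C5(OMe)=C6H–C7(=O)–C8(prenyl)2–C8a(=C4a)–O1, fused through C4a=C8a to a dihydropyran ring (O1, C2, C3, C4, C4a, C8a) that carries phenyl at C2 and hydroxyl at C4.

The hardest point is the quaternary carbon C8. Two prenyl groups must sit on the one ring carbon between the C7 carbonyl and the enol-ether carbon C8a, and not on C6 or on oxygen. In any aromatic flavonoid precursor C6 and C8 are both ortho to the 7-oxygen, and a second alkylation prefers the free position that keeps the arene.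

There are two stereocentres, C2 (S) and C4 (S), in a 2,4-cis relation. C2 is independent and must be set in the absolute sense. C4 can be controlled by C2 through hydride addition to a C4 ketone whose ring holds the C2 phenyl equatorial.

The groups are fragile. The C4 alcohol is allylic to the enol ether O1–C8a=C4a and ionises under acid. A C4 ketone precursor can open at O1–C2 by E1cB under base (the leaving group is a vinylogous carboxylate) and lose the C2 configuration. The two trisubstituted prenyl alkenes exclude strong acid, ozone and hydrogenation.

Two features of the structure are used: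

- **Local mirror plane of ring A.** Ring A taken alone has a mirror plane through C5 (OMe) and C8 (gem-diprenyl). C4a/C6 and C8a/C7 are therefore equivalent before the pyran ring is attached, and ring A can be built as a symmetric vinylogous acid in which the C6/C8 question does not exist.
- **C2 as the only hydrogen-bearing β-carbon.** In the oxidised (γ-pyrone) form of the pyran ring, C2 is the β-carbon of the vinylogous ester O1–C2=C3–C4=O. It is the only β-carbon of the bicycle that bears hydrogen, since C5 and C8a are fully substituted and oxygen-bearing. This allows the key step: a catalytic enantioselective conjugate phenylation at C2 of an achiral, fully elaborated ring A/pyranone core.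

## Retrosynthesis

**13 ⇒ 12.** The C4–H bond is cut: the carbinol becomes the ketone of the (2S)-dihydropyranone 12. Carrying the alcohol through earlier steps is ruled out by its lability, and setting C4 independently is unnecessary because C2 can control it. The precursor has one stereocentre less. The forward reduction must take the C4 carbonyl and leave the C7 carbonyl, add 1,2, and deliver hydride anti to the equatorial phenyl.

**12 ⇒ 10 + 11.** The C2–aryl bond is cut, giving the achiral bicyclic γ-pyrone 10 and phenylboronic acid 11. The neighbouring cuts, O1–C2 (oxa-Michael or displacement) and C2–C3 (aldol), lead to open-chain enones or hydroxy ketones on a ring A that is a vinylogous acid. Those equilibrate with 12 and would erode C2, or they need a chiral three-carbon fragment made separately. The C–C cut is irreversible in the forward sense, removes the only independent stereocentre and six carbons, and leaves a flat precursor. The forward step must provide facial control by a chiral catalyst, addition at C2 only, and tolerance of the prenyl alkenes.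

**10 ⇒ 8.** O1–C2 and C2=C3 are cut. C2 goes back to a one-carbon amide acetal and the pyranone to the acetyl group of 8 (C4 and C3) next to the C8a enol. This is preferred to closing a side-chain oxygen onto ring A, which could also attack C5 and expel methanol. Here the ring-A oxygen is the nucleophile and only the C8a oxygen is free. The precursor is monocyclic.

**8 ⇒ 6.** The C4a–C4 bond is cut (C-acetylation). In 6 the two ring CH carbons are related by the mirror plane through C5 and C8, so acylation can give only one compound. This is where the C6/C8 ambiguity of the aromatic series is avoided. The forward reaction needs C- over O-acylation, which an O-to-C acyl migration supplies.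

**6 ⇒ 5.** One ring bond of ring A is cut, between a carbonyl carbon and its CH neighbour (C8a–C4a in target numbering, or C7–C6, the same by symmetry). This gives the acyclic ester 5, in which the quaternary carbon and the methoxy group are already placed. Alkylating a preformed six-membered ring would let ring positions compete; this closure has only one productive mode. The forward step must achieve γ-deprotonation and C-acylation on the ester (a vinylogous Dieckmann condensation).

**5 ⇒ 3 ⇒ 1 + 2.** The ester and enol ether of 5 are traced to the enol lactone 3, and the two C–prenyl bonds of 3 are cut to give the pyranone 1 and prenyl acetate 2. C3 of 1 is the only nucleophilic carbon of that heteroarene, so double prenylation can only be geminal, and O-prenylation is reversible under palladium catalysis. Over steps 2 and 3 the ring oxygen of the pyranone is in effect exchanged for its methyl carbon, which turns the heterocycle into ring A.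

## Roads not taken

**Alternative 1:** the most obvious plan cuts the two C8–prenyl bonds last. (2S)-7-Hydroxy-5-methoxyflavanone A1 would be C-prenylated under base to the 8-prenyl flavanone A2 and then prenylated again at C8 to give 12, followed by reduction. The forward key step is a dearomative gem-diprenylation of a phenoxide. It is short, but ring A of A1 has lost its symmetry:
- C6 and C8 are both ortho to the 7-oxide.
- After the first alkylation the second electrophile prefers the still free C6 (which keeps the arene) or oxygen.
- The base needed opens the flavanone at O1–C2 by E1cB and racemises C2.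

The chosen plan makes the quaternary carbon on C3 of pyranone 1, where no other carbon competes, and sets C2 afterwards.

**Alternative 2:** cut O1–C2 as an oxa-Michael bond. C-Cinnamoylation of 6 would give the dearomatised chalcone A3, and a 6-endo oxa-Michael addition of the C8a enol under a chiral base or thiourea catalyst would give 12. The step count from 6 is one lower. However, the enol of A3 is a vinylogous acid and hence a good leaving group, so the ring closure is reversible and any enantioselectivity would drain away through retro-oxa-Michael opening. Asymmetric versions of this cyclisation rely on an extra activating group at C3 that the target lacks. The chosen plan sets C2 by an irreversible C–C bond formation.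

**Alternative 3:** cut C3–C4 and O1–C2 together. The oxadiene A4 (the 4-formyl derivative of 6 as its silyl enol ether, O=C8a–C4a=C4H–OSi) would undergo an inverse-demand hetero-Diels–Alder reaction with styrene A5 to give the 4-silyloxyflavan A6, and desilylation would give the target directly without a C4 ketone. The drawbacks:
- A donor-substituted oxadiene is a poor partner for an unactivated styrene.
- No dependable catalyst gives absolute control for this pair.
- The endo/exo ratio decides cis versus trans.
- Removing silicon from the ionisable C4 oxygen invites epimerisation or elimination.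

The chosen plan uses catalyst control of a known type for C2 and substrate control for C4.

Key step: step 6

Assumption: 6 and 8 are written as their conjugated enol tautomers (vinylogous acids); the diketo forms are the same compounds.

Assumption: the facial sense of the Pd(OCOCF3)2/t-BuPyOx catalyst on 10 is taken to follow that of simple cyclic enones, so the (R)-ligand is written for the 2S product; if the sense proves opposite, the (S)-ligand is used with nothing else changed.

## Route

Step 1
Reactants: 1 triacetic acid lactone (4-hydroxy-6-methyl-2H-pyran-2-one); 2 prenyl acetate (3-methylbut-2-en-1-yl acetate)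
Product: 3 6-methyl-3,3-bis(3-methylbut-2-en-1-yl)-2H-pyran-2,4(3H)-dione
Conditions: 2 (2.5 equiv), Pd(PPh3)4 (5 mol %), DBU (2.2 equiv), THF, 60 °C
Reagents that add atoms: none
Why: Double Tsuji–Trost allylation: the pyranone anion attacks the unsubstituted terminus of the π-prenyl complex of divalent palladium at C3, its only nucleophilic carbon; O-prenyl isomers re-ionise under zerovalent palladium and drain to the C-alkylated product, and the second prenylation at C3 dearomatises the heterocycle and forms the quaternary carbon (no stereocentre).

Step 2
Reactants: 3 6-methyl-3,3-bis(3-methylbut-2-en-1-yl)-2H-pyran-2,4(3H)-dione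
Product: 5 methyl (E)-5-methoxy-2,2-bis(3-methylbut-2-en-1-yl)-3-oxohex-4-enoate, via diketo ester 4 (not isolated)
Conditions: NaOMe (1.1 equiv), MeOH, 0 °C; then TsOH·H2O (1.2 equiv), HC(OMe)3 (3 equiv), 23 °C
Reagents that add atoms: sodium methoxide, C[O-].[Na+]; trimethyl orthoformate, COC(OC)OC
Why: Methanolysis of the enol lactone (an activated ester) opens the ring to β-diketone 4; acid-catalysed enol ether formation with the orthoformate then occurs at the unhindered acetyl carbonyl and not at the neopentyl ketone beside the quaternary carbon, which places the methoxy group para to the gem-diprenyl carbon of the future ring A.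

Step 3
Reactants: 5 methyl (E)-5-methoxy-2,2-bis(3-methylbut-2-en-1-yl)-3-oxohex-4-enoate
Product: 6 5-hydroxy-3-methoxy-6,6-bis(3-methylbut-2-en-1-yl)cyclohexa-2,4-dien-1-one
Conditions: KOtBu (2.2 equiv), THF/t-BuOH (10:1), 0 to 40 °C; then 1 M HCl to pH 3, 0 °C
Reagents that add atoms: none
Why: Vinylogous Dieckmann condensation: reversible γ-deprotonation of the β-methoxy enone (no α'-hydrogen competes because C2 is quaternary) gives a dienolate whose terminal carbon acylates on the methyl ester in a 6-(enolexo)-exo-trig closure, driven by formation of the stabilised, mirror-symmetric anion of the vinylogous acid 6 (no stereocentre).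

Step 4
Reactants: 6 5-hydroxy-3-methoxy-6,6-bis(3-methylbut-2-en-1-yl)cyclohexa-2,4-dien-1-one
Product: 8 4-acetyl-5-hydroxy-3-methoxy-6,6-bis(3-methylbut-2-en-1-yl)cyclohexa-2,4-dien-1-one, via enol acetate 7 (not isolated)
Conditions: Ac2O (1.2 equiv), Et3N (2.5 equiv), CH2Cl2, 0 °C; then DMAP (0.5 equiv), 40 °C
Reagents that add atoms: acetic anhydride, CC(=O)OC(C)=O
Why: O-Acylation followed by DMAP-mediated O-to-C acyl migration (the Fries-type rearrangement used to make 2-acyl-1,3-diones); the anion of 6 is mirror-symmetric, so both ring CH positions are the same and only one C-acetyl compound can form, with the chelated enol 8 as the thermodynamic sink.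

Step 5
Reactants: 8 4-acetyl-5-hydroxy-3-methoxy-6,6-bis(3-methylbut-2-en-1-yl)cyclohexa-2,4-dien-1-one
Product: 10 5-methoxy-8,8-bis(3-methylbut-2-en-1-yl)-4H-chromene-4,7(8H)-dione, via enaminone 9 (not isolated)
Conditions: Me2NCH(OMe)2 (2 equiv), toluene, 80 °C; then AcOH, 23 °C
Reagents that add atoms: N,N-dimethylformamide dimethyl acetal, COC(OC)N(C)C
Why: Condensation of the acetyl CH3 with the amide acetal gives enaminone 9, and the C8a hydroxyl, the only free OH, adds to its β-carbon with loss of dimethylamine (6-endo addition–elimination, the standard chromone annulation of ortho-hydroxyaryl methyl ketones and 2-acetyl-1,3-diones), so O1 can only be joined to C8a.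

Step 6
Reactants: 10 5-methoxy-8,8-bis(3-methylbut-2-en-1-yl)-4H-chromene-4,7(8H)-dione; 11 phenylboronic acid
Product: 12 (2S)-5-methoxy-8,8-bis(3-methylbut-2-en-1-yl)-2-phenyl-2,3-dihydro-4H-chromene-4,7(8H)-dione
Conditions: 11 (2 equiv), Pd(OCOCF3)2 (5 mol %), (R)-4-tert-butyl-2-(pyridin-2-yl)-4,5-dihydrooxazole [(R)-t-BuPyOx] (6 mol %), NH4PF6 (30 mol %), H2O (5 equiv), ClCH2CH2Cl, 60 °C, air
Reagents that add atoms: none
Why: Transmetalation of 11 to the cationic pyridine-oxazoline complex of divalent palladium gives an aryl–palladium species that binds the C2=C3 bond of 10 and inserts it with phenyl going to C2 and palladium to C3; the palladium enolate is then protonated by water, which turns the catalyst over without a redox change. The closest known reaction type is the palladium/pyridine-oxazoline-catalysed asymmetric conjugate addition of arylboronic acids to chromones and other cyclic β-substituted enones (a Hayashi–Miyaura-type addition). No ring is closed; the γ-pyrone ring is dearomatised and C2 becomes the only new stereocentre. Its configuration is set by the catalyst alone: the tert-butyl group on the oxazoline blocks one face of the flat, achiral enone in the insertion step, and the ligand antipode is chosen for 2S. The step needs regioselectivity for C2, which the substrate secures because C2 is the only hydrogen-bearing β-carbon (C5 and C8a are tetrasubstituted and oxygen-bearing). It also needs chemoselectivity over the two prenyl alkenes, which are trisubstituted and electron-rich and therefore slow to insert into an aryl–palladium bond. Conjugate addition should win over a Heck-type outcome because syn-insertion leaves no hydrogen syn to palladium at C2. The near-neutral, weakly acidic medium avoids E1cB opening of O1–C2 in 12, so the new configuration should persist.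

Step 7
Reactants: 12 (2S)-5-methoxy-8,8-bis(3-methylbut-2-en-1-yl)-2-phenyl-2,3-dihydro-4H-chromene-4,7(8H)-dione
Product: 13 pongaflavanol, (2S,4S)-4-hydroxy-5-methoxy-8,8-bis(3-methylbut-2-en-1-yl)-2-phenyl-3,4-dihydro-2H-chromen-7(8H)-one
Conditions: NaBH4 (1.0 equiv), CeCl3·7H2O (1.1 equiv), MeOH/CH2Cl2, −78 °C; pH 7 phosphate buffer
Reagents that add atoms: none
Why: Luche reduction: the cerium-activated borohydride adds 1,2 to the C4 carbonyl, which has an unhindered CH2 neighbour, in preference to the C7 carbonyl, which is flanked by the quaternary C8 and is a doubly vinylogous ester; hydride enters axially on the half-chair that holds the C2 phenyl equatorial, which gives the equatorial 4-hydroxyl, that is the 2,4-cis (2S,4S) alcohol, as in the reduction of flavanones to cis-flavan-4-ols.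

## Compound list

1 | triacetic acid lactone (4-hydroxy-6-methyl-2H-pyran-2-one) | CC1=CC(O)=CC(=O)O1 | starting material
2 | prenyl acetate (3-methylbut-2-en-1-yl acetate) | CC(=O)OCC=C(C)C | starting material
3 | 6-methyl-3,3-bis(3-methylbut-2-en-1-yl)-2H-pyran-2,4(3H)-dione | CC1=CC(=O)C(CC=C(C)C)(CC=C(C)C)C(=O)O1 | intermediate
4 | methyl 2,2-bis(3-methylbut-2-en-1-yl)-3,5-dioxohexanoate | COC(=O)C(CC=C(C)C)(CC=C(C)C)C(=O)CC(C)=O | intermediate
5 | methyl (E)-5-methoxy-2,2-bis(3-methylbut-2-en-1-yl)-3-oxohex-4-enoate | COC(=O)C(CC=C(C)C)(CC=C(C)C)C(=O)/C=C(\C)OC | intermediate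
6 | 5-hydroxy-3-methoxy-6,6-bis(3-methylbut-2-en-1-yl)cyclohexa-2,4-dien-1-one | COC1=CC(=O)C(CC=C(C)C)(CC=C(C)C)C(O)=C1 | intermediate
7 | 3-methoxy-5-oxo-6,6-bis(3-methylbut-2-en-1-yl)cyclohexa-1,3-dien-1-yl acetate | COC1=CC(=O)C(CC=C(C)C)(CC=C(C)C)C(OC(C)=O)=C1 | intermediate
8 | 4-acetyl-5-hydroxy-3-methoxy-6,6-bis(3-methylbut-2-en-1-yl)cyclohexa-2,4-dien-1-one | COC1=CC(=O)C(CC=C(C)C)(CC=C(C)C)C(O)=C1C(C)=O | intermediate
9 | 4-[(E)-3-(dimethylamino)prop-2-enoyl]-5-hydroxy-3-methoxy-6,6-bis(3-methylbut-2-en-1-yl)cyclohexa-2,4-dien-1-one | COC1=CC(=O)C(CC=C(C)C)(CC=C(C)C)C(O)=C1C(=O)/C=C/N(C)C | intermediate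
10 | 5-methoxy-8,8-bis(3-methylbut-2-en-1-yl)-4H-chromene-4,7(8H)-dione | COC1=CC(=O)C(CC=C(C)C)(CC=C(C)C)C2=C1C(=O)C=CO2 | intermediate
11 | phenylboronic acid | OB(O)c1ccccc1 | starting material
12 | (2S)-5-methoxy-8,8-bis(3-methylbut-2-en-1-yl)-2-phenyl-2,3-dihydro-4H-chromene-4,7(8H)-dione | COC1=CC(=O)C(CC=C(C)C)(CC=C(C)C)C2=C1C(=O)C[C@@H](c1ccccc1)O2 | intermediate
13 | pongaflavanol, (2S,4S)-4-hydroxy-5-methoxy-8,8-bis(3-methylbut-2-en-1-yl)-2-phenyl-3,4-dihydro-2H-chromen-7(8H)-one | COC1=CC(=O)C(CC=C(C)C)(CC=C(C)C)C2=C1[C@@H](O)C[C@@H](c1ccccc1)O2 | target

## Step count and least certain steps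

Total step count: 7. Longest linear sequence: 7 steps (1 to 13).

**Step 6 (key step).**
- Facial selectivity may be lower than on simple chromones, because the peri methoxy group at C5 and the cross-conjugated ring A change how the enone sits in the chiral pocket.
- Water may open the γ-pyrone at C2 before insertion.
- Reversible coordination of the prenyl alkenes to the cationic palladium may slow turnover.
- Partial E1cB opening and reclosure of the product would erode the enantiomeric purity.

Fallback by known chemistry, setting out from 6 and returning at 12; C2 is taken from the chiral pool and O1–C2 is closed by displacement: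
- Commercial ethyl (R)-3-hydroxy-3-phenylpropanoate is silylated (TBSCl, imidazole) to ethyl (R)-3-(tert-butyldimethylsilyloxy)-3-phenylpropanoate F1.
- F1 is saponified (LiOH, aqueous THF) to (R)-3-(tert-butyldimethylsilyloxy)-3-phenylpropanoic acid F2.
- Carbodiimide/DMAP coupling of F2 with 6 (O-acylation and acyl migration as in step 4) gives 4-[(R)-3-(tert-butyldimethylsilyloxy)-3-phenylpropanoyl]-5-hydroxy-3-methoxy-6,6-bis(3-methylbut-2-en-1-yl)cyclohexa-2,4-dien-1-one F3.
- HF·pyridine frees 4-[(R)-3-hydroxy-3-phenylpropanoyl]-5-hydroxy-3-methoxy-6,6-bis(3-methylbut-2-en-1-yl)cyclohexa-2,4-dien-1-one F4.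
- Mitsunobu cyclisation (PPh3, diisopropyl azodicarboxylate) with the chelated enol as the acidic oxygen nucleophile closes O1–C2 with inversion, R to S, and gives 12.

**Step 1.**
- The reaction may stop after the first prenylation, because the second alkylation builds a quaternary carbon.
- Alkylation may divert to oxygen or to C5.
- Attack may occur at the substituted terminus of the prenyl complex.

Fallback, setting out from 2 and returning at 4; the quaternary carbon is made on an acyclic β-keto ester and the chain is then extended:
- Commercial methyl acetoacetate, in place of 1, is doubly C-prenylated with 2 (Pd(PPh3)4, DBU) to methyl 2-acetyl-5-methyl-2-(3-methylbut-2-en-1-yl)hex-4-enoate F5.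
- The only enolisable position of F5, its acetyl CH3, is C-acetylated by soft enolisation (MgBr2·OEt2, i-Pr2NEt, acetyl chloride) to give 4.
- 4 is taken on under the acid half of step 2 to 5.

**Step 3.**
- Deprotonation may give the dienolate geometry in which the carbanion terminus points away from the ester, so that ring closure depends on re-equilibration.
- Alkoxide may attack the C3 ketone (retro-Claisen cleavage).
- Intermolecular condensation may compete.

Fallback, setting out from 4 (isolated after the NaOMe half of step 2) and returning at 6; the order of ring closure and enol ether formation is reversed: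
- The dianion of the β-diketone (LiN(i-Pr)2, 2.5 equiv, THF, −78 to 0 °C) undergoes Dieckmann closure to 2,2-bis(3-methylbut-2-en-1-yl)cyclohexane-1,3,5-trione F6.
- Acid-catalysed enol ether formation (HC(OMe)3, MeOH, TsOH·H2O cat.) at the carbonyl remote from the quaternary carbon, the least hindered one, gives 6.

**Step 7.**
- Hydride may add to the C7 carbonyl or in conjugate fashion.
- Hydride may be delivered to the wrong face of C4.
- The allylic C4 alcohol may ionise during work-up or chromatography.

Fallback, setting out from 12 and returning at 13; substrate-controlled borohydride delivery is replaced by a catalyst-controlled outer-sphere transfer hydrogenation: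
- Reagents are RuCl[(S,S)-TsDPEN](p-cymene) with HCO2H/Et3N in CH2Cl2.
- By the usual model for aryl-type ketones this should deliver the 4S alcohol, matched with the substrate preference.
- Such catalysts do not reduce a hindered, non-aryl carbonyl like C7.
- Chromatography is run on triethylamine-deactivated silica.
- No new compound is involved.

## Further compounds

F1 | step 6 | ethyl (R)-3-(tert-butyldimethylsilyloxy)-3-phenylpropanoate | CCOC(=O)C[C@@H](O[Si](C)(C)C(C)(C)C)c1ccccc1
F2 | step 6 | (R)-3-(tert-butyldimethylsilyloxy)-3-phenylpropanoic acid | OC(=O)C[C@@H](O[Si](C)(C)C(C)(C)C)c1ccccc1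
F3 | step 6 | 4-[(R)-3-(tert-butyldimethylsilyloxy)-3-phenylpropanoyl]-5-hydroxy-3-methoxy-6,6-bis(3-methylbut-2-en-1-yl)cyclohexa-2,4-dien-1-one | COC1=CC(=O)C(CC=C(C)C)(CC=C(C)C)C(O)=C1C(=O)C[C@@H](O[Si](C)(C)C(C)(C)C)c1ccccc1
F4 | step 6 | 4-[(R)-3-hydroxy-3-phenylpropanoyl]-5-hydroxy-3-methoxy-6,6-bis(3-methylbut-2-en-1-yl)cyclohexa-2,4-dien-1-one | COC1=CC(=O)C(CC=C(C)C)(CC=C(C)C)C(O)=C1C(=O)C[C@@H](O)c1ccccc1
F5 | step 1 | methyl 2-acetyl-5-methyl-2-(3-methylbut-2-en-1-yl)hex-4-enoate | COC(=O)C(CC=C(C)C)(CC=C(C)C)C(C)=O
F6 | step 3 | 2,2-bis(3-methylbut-2-en-1-yl)cyclohexane-1,3,5-trione | O=C1CC(=O)CC(=O)C1(CC=C(C)C)CC=C(C)C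
F0 | step 7 | none | none
A1 | alternative 1 | (2S)-7-hydroxy-5-methoxyflavanone | COc1cc(O)cc2c1C(=O)C[C@@H](c1ccccc1)O2
A2 | alternative 1 | (2S)-7-hydroxy-5-methoxy-8-(3-methylbut-2-en-1-yl)flavanone | COc1cc(O)c(CC=C(C)C)c2c1C(=O)C[C@@H](c1ccccc1)O2
A3 | alternative 2 | 4-[(E)-3-phenylprop-2-enoyl]-5-hydroxy-3-methoxy-6,6-bis(3-methylbut-2-en-1-yl)cyclohexa-2,4-dien-1-one | COC1=CC(=O)C(CC=C(C)C)(CC=C(C)C)C(O)=C1C(=O)/C=C/c1ccccc1
A4 | alternative 3 | 4-[(tert-butyldimethylsilyloxy)methylidene]-5-methoxy-2,2-bis(3-methylbut-2-en-1-yl)cyclohex-5-ene-1,3-dione | COC1=CC(=O)C(CC=C(C)C)(CC=C(C)C)C(=O)C1=CO[Si](C)(C)C(C)(C)C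
A5 | alternative 3 | styrene | C=Cc1ccccc1
A6 | alternative 3 | 4-(tert-butyldimethylsilyloxy)-5-methoxy-8,8-bis(3-methylbut-2-en-1-yl)-2-phenyl-3,4-dihydro-2H-chromen-7(8H)-one (racemic) | COC1=CC(=O)C(CC=C(C)C)(CC=C(C)C)C2=C1C(O[Si](C)(C)C(C)(C)C)CC(c1ccccc1)O2
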